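**Plan**
- Numbering the chain from the ester carbon C1, the dioxane carbons C3, C4, C5 and C6 would form a cyclobutane if C3 were bonded to C6. The retrosynthesis therefore takes O1–O2 out as O2 (cutting C6–O1 and O2–C3) and closes C3–C6 to a 1-hydroxycyclobutylacetate.
- The cyclobutanol is cut at C2–C3 (ester enolate plus cyclobutanone), at C4–CH3 (auxiliary-directed methylation) and at C3–C6/C5–C6 (cyclopropylide spiroannulation of a methyl ketone).
- The methyl ketone is cut at C11–C12 (copper-catalysed coupling with a 5-phenylpentyl Grignard reagent) and at C6–CH3 (MeMgBr on citronellal).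
- Forward: the C6–C16 chain is assembled first, the cyclobutane is then built on the ketone carbon, the C4 methyl and the acetate arm follow, and the 1,2-dioxane is closed last by O2 insertion.
- Stereochemistry: C8 comes from (R)-citronellol and C4 from a SAMP-hydrazone methylation. C6 forms from a planar radical as both epimers, which are separated; C3 settles thermodynamically with the anomeric OH axial.

Key step: step 12

Remark: three centres that are destroyed later (the carbinol carbons made in steps 2 and 11 and the quaternary ring carbon made in step 7, the future C6) are carried as epimer mixtures, so names and SMILES leave them undefined.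

**Step 1**
Reactants: 1 (R)-citronellol
Product: 2 (R)-citronellal, (3R)-3,7-dimethyloct-6-enal
Conditions: 2,2,6,6-tetramethylpiperidin-1-oxyl (TEMPO, cat.), PhI(OAc)2, CH2Cl2, rt
Reagents that add atoms: none
Why: Oxoammonium (TEMPO/PhI(OAc)2) oxidation of a primary alcohol stops at the aldehyde and touches neither the trisubstituted alkene nor the β-stereocentre.

**Step 2**
Reactants: 2 (R)-citronellal
Product: 3 (4R)-4,8-dimethylnon-7-en-2-ol (both C2 epimers)
Conditions: MeMgBr, Et2O, 0 °C; aqueous work-up
Reagents that add atoms: methylmagnesium bromide, C[Mg]Br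
Why: Grignard addition to the aldehyde installs the carbon that becomes the C6 methyl group; the new carbinol centre forms without control, which is immaterial because step 6 oxidises it.

**Step 3**
Reactants: 3 (4R)-4,8-dimethylnon-7-en-2-ol
Product: 4 (4R)-4-methylheptane-1,6-diol (both C6 epimers)
Conditions: O3, CH2Cl2/MeOH, −78 °C; then NaBH4, −78 °C to rt
Reagents that add atoms: ozone, [O-][O+]=O
Why: Ozonolysis of the electron-rich trisubstituted alkene with reductive NaBH4 work-up (Criegee cleavage) trims the prenyl terminus to a primary alcohol before any arene is present.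

**Step 4**
Reactants: 4 (4R)-4-methylheptane-1,6-diol
Product: 5 (4R)-6-hydroxy-4-methylheptyl 4-methylbenzenesulfonate
Conditions: TsCl (1.05 equiv), pyridine, CH2Cl2, −10 to 0 °C
Reagents that add atoms: 4-methylbenzenesulfonyl chloride, Cc1ccc(cc1)S(=O)(=O)Cl
Why: Kinetic sulfonylation distinguishes the unhindered primary hydroxyl from the secondary one, a standard selective monotosylation of a primary–secondary diol.

**Step 5**
Reactants: 5 (4R)-6-hydroxy-4-methylheptyl 4-methylbenzenesulfonate; 6 (5-bromopentyl)benzene
Product: 8 (4R)-4-methyl-12-phenyldodecan-2-ol, via 5-phenylpentylmagnesium bromide 7 (not isolated)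
Conditions: 6, Mg, THF, 40 °C; then 5, Li2CuCl4 (cat.), THF, −78 °C to rt (3 equiv of 7); aqueous work-up
Reagents that add atoms: none
Why: Copper-catalysed sp3–sp3 cross-coupling of a primary tosylate with a primary Grignard reagent (Kochi-type coupling with Li2CuCl4) joins C11 to C12, the free hydroxyl being carried as its magnesium alkoxide by the first equivalent of 7.

**Step 6**
Reactants: 8 (4R)-4-methyl-12-phenyldodecan-2-ol
Product: 9 (4R)-4-methyl-12-phenyldodecan-2-one
Conditions: Dess–Martin periodinane, CH2Cl2, rt
Reagents that add atoms: none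
Why: Dess–Martin oxidation of the secondary alcohol gives the methyl ketone and erases the undefined carbinol centre, while the β-stereocentre cannot epimerise.

**Step 7**
Reactants: 9 (4R)-4-methyl-12-phenyldodecan-2-one; 10 cyclopropyldiphenylsulfonium tetrafluoroborate
Product: 13 2-methyl-2-[(2R)-2-methyl-10-phenyldecyl]cyclobutan-1-one (both C2 epimers), via sulfonium cyclopropylide 11 (not isolated), via oxaspiropentane adduct 12 (not isolated)
Conditions: KOH (powdered), DMSO, 25 °C; then 1 M aq. HBF4, Et2O, rt
Reagents that add atoms: none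
Why: Trost spiroannulation, in which the sulfonium cyclopropylide adds to the ketone and expels Ph2S to give the oxaspiropentane, whose acid-promoted opening to a cyclopropylcarbinyl cation and 1,2-shift (semipinacol-type ring expansion) delivers the α-quaternary cyclobutanone; the quaternary centre forms as both epimers, which is accepted because step 12 planarises it.

**Step 8**
Reactants: 13 2-methyl-2-[(2R)-2-methyl-10-phenyldecyl]cyclobutan-1-one
Product: 14 (E)-N-[(2S)-2-(methoxymethyl)pyrrolidin-1-yl]-2-methyl-2-[(2R)-2-methyl-10-phenyldecyl]cyclobutan-1-imine (SAMP hydrazone)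
Conditions: SAMP (1.2 equiv), 4-methylbenzenesulfonic acid (cat.), cyclohexane, reflux, Dean–Stark
Reagents that add atoms: (S)-1-amino-2-(methoxymethyl)pyrrolidine (SAMP), COC[C@@H]1CCCN1N
Why: Acid-catalysed condensation (Enders hydrazone formation) is driven by water removal and by the high carbonyl reactivity of the strained ketone, and places the amino group anti to the quaternary carbon.

**Step 9**
Reactants: 14 SAMP hydrazone of 13
Product: 16 (E,4R)-N-[(2S)-2-(methoxymethyl)pyrrolidin-1-yl]-2,4-dimethyl-2-[(2R)-2-methyl-10-phenyldecyl]cyclobutan-1-imine, via lithium azaenolate 15 (not isolated)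
Conditions: LiN(iPr)2 (LDA), THF, 0 °C; then MeI, −95 °C to rt
Reagents that add atoms: iodomethane, CI
Why: Enders SAMP-hydrazone alkylation, in which only C4 carries α-hydrogens and the methoxy-chelated lithium azaenolate is methylated on the face dictated by the auxiliary, which should set C4 as R in both C2 epimers (the same sense that gives (R)-2-methylcyclohexanone from cyclohexanone).

**Step 10**
Reactants: 16 methylated SAMP hydrazone
Product: 17 (4R)-2,4-dimethyl-2-[(2R)-2-methyl-10-phenyldecyl]cyclobutan-1-one (both C2 epimers)
Conditions: saturated aq. oxalic acid, Et2O, rt (two-phase)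
Reagents that add atoms: water, O
Why: Two-phase oxalic acid hydrolysis of the hydrazone releases the ketone under conditions too mild to enolise the strained cyclobutanone, so the C4 centre should survive, and the auxiliary is recovered from the aqueous layer.

**Step 11**
Reactants: 17 (4R)-2,4-dimethyl-2-[(2R)-2-methyl-10-phenyldecyl]cyclobutan-1-one; 18 methyl acetate
Product: 20 methyl 2-[(4R)-1-hydroxy-2,4-dimethyl-2-[(2R)-2-methyl-10-phenyldecyl]cyclobutyl]acetate (C1 and C2 epimers), via lithium 1-methoxyethenolate 19 (not isolated)
Conditions: 18, LiN(iPr)2, THF, −78 °C; then 17, −78 °C; AcOH quench at −78 °C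
Reagents that add atoms: none
Why: Aldol-type addition of the lithium ester enolate to the strained, highly electrophilic cyclobutanone, quenched cold to suppress retro-aldol; the carbinol configuration is irrelevant because this carbon passes through the C3 ketone in step 12.

**Step 12**
Reactants: 20 methyl 2-[(4R)-1-hydroxy-2,4-dimethyl-2-[(2R)-2-methyl-10-phenyldecyl]cyclobutyl]acetate; 21 dioxygen
Product: 23 methyl 2-[(3S,4R,6S)-3-hydroxy-4,6-dimethyl-6-[(2R)-2-methyl-10-phenyldecyl]-1,2-dioxan-3-yl]acetate (CNP0271894.1), via open-chain hydroperoxy ketone 22 (not isolated)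
Conditions: Co(acac)2 (20 mol %), O2 (1 atm), CH2Cl2, rt; chromatographic separation from the C6 epimer
Reagents that add atoms: none
Why: The alcohol exchanges onto cobalt that O2 has raised from the divalent to the trivalent state, Co–O homolysis gives the cyclobutyloxy radical, β-scission of the ring bond to the quaternary carbon (C3–C6 in chain numbering) releases the ring strain and leaves the C3 ketone and a tertiary C6 radical, and this radical captures O2 and is released, after trapping of the peroxyl radical by divalent cobalt and exchange with the next molecule of 20, as hydroperoxy ketone 22. The closest known reaction type is the cobalt-catalysed aerobic oxidative ring expansion of cyclobutanols to 1,2-dioxan-3-ols, the homologue of the oxygenation of cyclopropanols to 1,2-dioxolan-3-ols. The 1,2-dioxane closes by reversible 6-exo-trig addition of the hydroperoxide oxygen to the C3 carbonyl, so the step forms C6–O1 and O2–C3. C6 is created from a planar, unbiased radical and should form as both epimers, which are diastereomers (C4 and C8 are fixed) and are separated by chromatography, whereas C3 is set thermodynamically by the reversible hemiketalisation, which places the anomeric OH axial, cis to the C4 methyl, and CH2CO2Me equatorial, that is 3S in the 6S series. The step needs regioselective scission toward the quaternary carbon and not toward C4 or the exocyclic CH2CO2Me bond, which the substrate secures because only that cleavage gives a tertiary radical while an exocyclic cleavage would release no strain. The neutral conditions should leave the ester, the C4 α-centre and the benzylic positions untouched.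

**Compound list**
1 | (R)-citronellol, (3R)-3,7-dimethyloct-6-en-1-ol | OCC[C@H](C)CCC=C(C)C | starting material
2 | (R)-citronellal, (3R)-3,7-dimethyloct-6-enal | O=CC[C@H](C)CCC=C(C)C | intermediate
3 | (4R)-4,8-dimethylnon-7-en-2-ol, both C2 epimers | CC(O)C[C@H](C)CCC=C(C)C | intermediate
4 | (4R)-4-methylheptane-1,6-diol, both C6 epimers | CC(O)C[C@H](C)CCCO | intermediate
5 | (4R)-6-hydroxy-4-methylheptyl 4-methylbenzenesulfonate | CC(O)C[C@H](C)CCCOS(=O)(=O)c1ccc(C)cc1 | intermediate
6 | (5-bromopentyl)benzene | BrCCCCCc1ccccc1 | starting material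
7 | 5-phenylpentylmagnesium bromide, formed in the flask | Br[Mg]CCCCCc1ccccc1 | intermediate
8 | (4R)-4-methyl-12-phenyldodecan-2-ol, both C2 epimers | CC(O)C[C@H](C)CCCCCCCCc1ccccc1 | intermediate
9 | (4R)-4-methyl-12-phenyldodecan-2-one | CC(=O)C[C@H](C)CCCCCCCCc1ccccc1 | intermediate
10 | cyclopropyldiphenylsulfonium tetrafluoroborate | F[B-](F)(F)F.C1CC1[S+](c1ccccc1)c1ccccc1 | starting material
11 | diphenylsulfonium cyclopropylide, formed in the flask | [C-]1(CC1)[S+](c1ccccc1)c1ccccc1 | intermediate
12 | 2-methyl-2-[(2R)-2-methyl-10-phenyldecyl]-1-oxaspiro[2.2]pentane, both C2 epimers, formed in the flask | CC1(C[C@H](C)CCCCCCCCc2ccccc2)OC12CC2 | intermediate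
13 | 2-methyl-2-[(2R)-2-methyl-10-phenyldecyl]cyclobutan-1-one, both C2 epimers | O=C1CCC1(C)C[C@H](C)CCCCCCCCc1ccccc1 | intermediate
14 | (E)-N-[(2S)-2-(methoxymethyl)pyrrolidin-1-yl]-2-methyl-2-[(2R)-2-methyl-10-phenyldecyl]cyclobutan-1-imine, both C2 epimers | COC[C@@H]1CCCN1/N=C2\CCC2(C)C[C@H](C)CCCCCCCCc3ccccc3 | intermediate
15 | lithium [(2S)-2-(methoxymethyl)pyrrolidin-1-yl]{4-methyl-4-[(2R)-2-methyl-10-phenyldecyl]cyclobut-1-en-1-yl}azanide (azaenolate of 14), formed in the flask | COC[C@@H]1CCCN1N([Li])C2=CCC2(C)C[C@H](C)CCCCCCCCc3ccccc3 | intermediate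
16 | (E,4R)-N-[(2S)-2-(methoxymethyl)pyrrolidin-1-yl]-2,4-dimethyl-2-[(2R)-2-methyl-10-phenyldecyl]cyclobutan-1-imine, both C2 epimers | COC[C@@H]1CCCN1/N=C2\[C@H](C)CC2(C)C[C@H](C)CCCCCCCCc3ccccc3 | intermediate
17 | (4R)-2,4-dimethyl-2-[(2R)-2-methyl-10-phenyldecyl]cyclobutan-1-one, both C2 epimers | O=C1[C@H](C)CC1(C)C[C@H](C)CCCCCCCCc1ccccc1 | intermediate
18 | methyl acetate | COC(C)=O | starting material
19 | lithium 1-methoxyethen-1-olate (lithium enolate of methyl acetate), formed in the flask | C=C(O[Li])OC | intermediate
20 | methyl 2-[(4R)-1-hydroxy-2,4-dimethyl-2-[(2R)-2-methyl-10-phenyldecyl]cyclobutyl]acetate, C1 and C2 epimers | COC(=O)CC1(O)[C@H](C)CC1(C)C[C@H](C)CCCCCCCCc1ccccc1 | intermediate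
21 | dioxygen | O=O | starting material
22 | methyl (4R,8R)-6-hydroperoxy-4,6,8-trimethyl-3-oxo-16-phenylhexadecanoate, both C6 epimers, formed in the flask | COC(=O)CC(=O)[C@H](C)CC(C)(OO)C[C@H](C)CCCCCCCCc1ccccc1 | intermediate
23 | methyl 2-[(3S,4R,6S)-3-hydroxy-4,6-dimethyl-6-[(2R)-2-methyl-10-phenyldecyl]-1,2-dioxan-3-yl]acetate | COC(=O)C[C@]1(O)OO[C@@](C)(C[C@H](C)CCCCCCCCc2ccccc2)C[C@H]1C | target

Total step count: 12 (the Grignard reagent 7 is made within step 5).
Longest linear sequence: 12 steps, from 1 to 23.

**Steps most likely to fail**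

1. Step 12. The hindered tertiary alcohol may enter the cobalt cycle only slowly, and cobalt may break down hydroperoxide 22 before it closes.
 - The fallback sets out from 20 and comes back at 23: the alkoxy radical is made without cobalt and the peroxide is introduced afterwards by hydrogen-atom transfer to an olefin.
 - NaOCl/AcOH should convert 20 into the tertiary hypochlorite methyl 2-[(4R)-1-(chlorooxy)-2,4-dimethyl-2-[(2R)-2-methyl-10-phenyldecyl]cyclobutyl]acetate F1.
 - Light-initiated chain fragmentation of F1 (the same β-scission, with chlorine transfer) should give the γ-chloro ketone methyl (4R,8R)-6-chloro-4,6,8-trimethyl-3-oxo-16-phenylhexadecanoate F2.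
 - KOtBu (2.2 equiv, the first equivalent masking the β-keto ester as its enolate) should eliminate HCl to an olefin mixture represented by methyl (4R,8R)-4,8-dimethyl-6-methylidene-3-oxo-16-phenylhexadecanoate F3.
 - Isayama–Mukaiyama hydroperoxysilylation (Co(acac)2, O2, Et3SiH), in which every olefin isomer converges on the same tertiary C6 radical, should give methyl (4R,8R)-4,6,8-trimethyl-3-oxo-16-phenyl-6-[(triethylsilyl)peroxy]hexadecanoate F4.
 - Desilylation (HF·pyridine, THF) frees 22, which closes to 23 and its C6 epimer as in the main route.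

2. Step 9. Metalation of the strained, hindered hydrazone may stay incomplete, and facial control by the auxiliary may erode in the C2 epimer whose larger ring substituent lies on the face the auxiliary directs to.
 - The fallback sets out from 13 and comes back at 17, giving up auxiliary control in favour of late recycling.
 - Direct methylation of 13 (LiN(iPr)2, THF, −78 °C; MeI) should give 17 together with its C4 epimer (4S)-2,4-dimethyl-2-[(2R)-2-methyl-10-phenyldecyl]cyclobutan-1-one F5.
 - The mixture is taken through steps 11 and 12, where F5 becomes methyl 2-[(4S)-1-hydroxy-2,4-dimethyl-2-[(2R)-2-methyl-10-phenyldecyl]cyclobutyl]acetate F6 and then, among the dioxanols, methyl 2-[(4S,6S)-3-hydroxy-4,6-dimethyl-6-[(2R)-2-methyl-10-phenyldecyl]-1,2-dioxan-3-yl]acetate F7.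
 - F7 is separated and its C4 centre equilibrated through the open hydroperoxy ketone with a catalytic amine base (DBU, CH2Cl2); the mixture of F7 and 23 is re-chromatographed and the remaining F7 recycled.
 - The two C4 epimers should differ little in energy (axial methyl against axial alkyl at C6), so each cycle is expected to convert only part of F7.

3. Step 11. Proton transfer from the α-methine of the hindered ketone to the basic enolate, or retro-aldol of the lithium aldolate on warming, may outrun addition.
 - The fallback sets out from 17 and comes back directly at 20.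
 - The basic enolate is replaced by a Lewis-acid-mediated Mukaiyama aldol addition of the neutral silyl ketene acetal 1-methoxy-1-(trimethylsilyloxy)ethene (TiCl4, CH2Cl2, −78 °C; aqueous work-up).
 - This activates the carbonyl instead of deprotonating next to it and adds no new compound (F0).

**Further compounds**
F1 | step 12 | methyl 2-[(4R)-1-(chlorooxy)-2,4-dimethyl-2-[(2R)-2-methyl-10-phenyldecyl]cyclobutyl]acetate | COC(=O)CC1(OCl)[C@H](C)CC1(C)C[C@H](C)CCCCCCCCc1ccccc1
F2 | step 12 | methyl (4R,8R)-6-chloro-4,6,8-trimethyl-3-oxo-16-phenylhexadecanoate | COC(=O)CC(=O)[C@H](C)CC(C)(Cl)C[C@H](C)CCCCCCCCc1ccccc1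
F3 | step 12 | methyl (4R,8R)-4,8-dimethyl-6-methylidene-3-oxo-16-phenylhexadecanoate | COC(=O)CC(=O)[C@H](C)CC(=C)C[C@H](C)CCCCCCCCc1ccccc1
F4 | step 12 | methyl (4R,8R)-4,6,8-trimethyl-3-oxo-16-phenyl-6-[(triethylsilyl)peroxy]hexadecanoate | COC(=O)CC(=O)[C@H](C)CC(C)(OO[Si](CC)(CC)CC)C[C@H](C)CCCCCCCCc1ccccc1
F5 | step 9 | (4S)-2,4-dimethyl-2-[(2R)-2-methyl-10-phenyldecyl]cyclobutan-1-one | O=C1[C@@H](C)CC1(C)C[C@H](C)CCCCCCCCc1ccccc1
F6 | step 9 | methyl 2-[(4S)-1-hydroxy-2,4-dimethyl-2-[(2R)-2-methyl-10-phenyldecyl]cyclobutyl]acetate | COC(=O)CC1(O)[C@@H](C)CC1(C)C[C@H](C)CCCCCCCCc1ccccc1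
F7 | step 9 | methyl 2-[(4S,6S)-3-hydroxy-4,6-dimethyl-6-[(2R)-2-methyl-10-phenyldecyl]-1,2-dioxan-3-yl]acetate | COC(=O)CC1(O)OO[C@@](C)(C[C@H](C)CCCCCCCCc2ccccc2)C[C@@H]1C
F0 | step 11 | none | none
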